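**Plan**
Feature used: ring D (C8–C14–C13–C16–C15) is a cyclopentanone whose carbonyl C15 sits on the quaternary C8, while C16 (bearing C17) is bonded to the carbinol bridgehead C13, 1,3 to C8 across ring C. C15 can therefore be a C8 acyl radical and C16/C17 an ethynyl group on C13.
Cuts: C16–H and both silyl ethers; C15–C16 (ring D); C13–C16; C8–C14 and C9–C11 (ring C, Diels–Alder); C8–C15; O–C7 and C9–C10 (lactone ring B); C10–C20; C5–C6.
Forward: ring A dienone → C5 vinyl → C20 and the C9–C8–C7 chain on C10 → spiro-lactone (ring B) → C8 ester and C8=C9 → ring C → C13 ethynyl carbinol → ring D by radical closure → C17 methyl → deprotection.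
Stereochemistry: C5 from a rhodium/(R)-BINAP conjugate vinylation (the only reagent-controlled centre); C10 by Michael addition anti to the C5 side chain; C8/C9 by diene approach anti to C5; C13 by equatorial acetylide attack; C16 by exo-face hydrogenation.

Key step: step 20

Locants follow ent-kaurane numbering: ring A = C1 (ketone), C2=C3, C4 (gem-dimethyl), C5 (bears C6), C10 (spiro); ring B = lactone C10–C20–O–C7(=O)–C8–C9; ring C = C8, C9, C11, C12, C13, C14; ring D = C8, C14, C13, C16, C15; C17 = methyl on C16. TBS = tert-butyldimethylsilyl, TES = triethylsilyl, Ar = 4-methoxyphenyl.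
Assumption: (R)-BINAP is taken to give the 5R adduct 4, by analogy with the known sense of induction on cyclohex-2-en-1-one; the antipodal ligand would be used if the sense were opposite.

**Route**

Step 1
Reactants: 1 4,4-dimethylcyclohex-2-en-1-one
Product: 2 4,4-dimethylcyclohexa-2,5-dien-1-one
Conditions: DDQ, 1,4-dioxane, reflux
Reagents that add atoms: none
Why: Quinone dehydrogenation of a cyclohexenone to the cross-conjugated dienone is standard, and the symmetrical dienone carries the ring A enone of the target and leaves C10 as the only enolisable position later on.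

Step 2
Reactants: 2 4,4-dimethylcyclohexa-2,5-dien-1-one; 3 potassium vinyltrifluoroborate
Product: 4 (R)-5-ethenyl-4,4-dimethylcyclohex-2-en-1-one
Conditions: [Rh(cod)2]BF4 (3 mol %), (R)-BINAP, PhMe–H2O, 100 °C
Reagents that add atoms: potassium vinyltrifluoroborate (3), C=C[B-](F)(F)F.[K+]
Why: Hayashi–Miyaura rhodium-catalysed asymmetric 1,4-addition of an alkenylboron reagent; both enone halves of 2 lead to the same product, so ligand-controlled face selection alone sets C5.

Step 3
Reactants: 4 (R)-5-ethenyl-4,4-dimethylcyclohex-2-en-1-one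
Product: 6 (S)-5-(hydroxymethyl)-4,4-dimethylcyclohex-2-en-1-one, via aldehyde 5 (not isolated)
Conditions: O3 (1 equiv), CH2Cl2–MeOH, pyridine, −78 °C; Me2S; then NaBH4, EtOH–CH2Cl2, −78 °C
Reagents that add atoms: ozone, [O-][O+]=O
Why: Ozonolysis should cleave the isolated vinyl group much faster than the conjugated, hindered enone, and NaBH4 at −78 °C should reduce the aldehyde but not the enone (chemoselective hydride reduction), the cold one-pot handling keeping C5 from epimerising.

Step 4
Reactants: 6 (S)-5-(hydroxymethyl)-4,4-dimethylcyclohex-2-en-1-one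
Product: 7 (S)-5-(tert-butyldimethylsilyloxymethyl)-4,4-dimethylcyclohex-2-en-1-one
Conditions: TBSCl, imidazole, DMF, 0 → 20 °C
Reagents that add atoms: tert-butyldimethylsilyl chloride, CC(C)(C)[Si](C)(C)Cl
Why: Standard silylation of a primary alcohol; the TBS ether should survive the basic, Lewis acidic and radical steps up to the final deprotection.

Step 5
Reactants: 7 (S)-5-(tert-butyldimethylsilyloxymethyl)-4,4-dimethylcyclohex-2-en-1-one; 8 ethyl formate
Product: 9 (5R,6Z)-5-(tert-butyldimethylsilyloxymethyl)-6-(hydroxymethylidene)-4,4-dimethylcyclohex-2-en-1-one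
Conditions: NaH, HCO2Et, EtOH (cat.), THF, 0 → 20 °C; aq. NH4Cl
Reagents that add atoms: ethyl formate (8), CCOC=O
Why: Claisen formylation; C10 is the only enolisable carbon of 7 (C2 is vinylic, C4 quaternary), so C20 can enter nowhere else.

Step 6
Reactants: 9 (5R,6Z)-5-(tert-butyldimethylsilyloxymethyl)-6-(hydroxymethylidene)-4,4-dimethylcyclohex-2-en-1-one; 10 2,2,2-trifluoroethyl acrylate
Product: 11 2,2,2-trifluoroethyl 3-[(1S,6R)-6-(tert-butyldimethylsilyloxymethyl)-1-formyl-5,5-dimethyl-2-oxocyclohex-3-en-1-yl]propanoate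
Conditions: Et3N (0.3 equiv), MeCN, 20 → 40 °C
Reagents that add atoms: 2,2,2-trifluoroethyl acrylate (10), C=CC(=O)OCC(F)(F)F
Why: Amine-catalysed Michael addition of a 2-formyl ketone; the acrylate should approach C10 of the planar enolate anti to the neighbouring C5 silyloxymethyl group, setting the quaternary centre with C9 trans and C20 cis to C6.

Step 7
Reactants: 11 2,2,2-trifluoroethyl 3-[(1S,6R)-6-(tert-butyldimethylsilyloxymethyl)-1-formyl-5,5-dimethyl-2-oxocyclohex-3-en-1-yl]propanoate
Product: 13 (6S,11R)-11-(tert-butyldimethylsilyloxymethyl)-10,10-dimethyl-2-oxaspiro[5.5]undec-8-ene-3,7-dione, via hydroxy ester 12 (not isolated)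
Conditions: NaBH4, EtOH–CH2Cl2, −78 °C; then PPTS (cat.), PhMe, 50 °C
Reagents that add atoms: none
Why: Chemoselective reduction of the aldehyde in the presence of the conjugated, α-quaternary ketone, followed by lactonisation of the primary alcohol onto the activated trifluoroethyl ester, closes ring B.

Step 8
Reactants: 13 (6S,11R)-11-(tert-butyldimethylsilyloxymethyl)-10,10-dimethyl-2-oxaspiro[5.5]undec-8-ene-3,7-dione; 14 allyl chloroformate
Product: 15 allyl (6S,11R)-11-(tert-butyldimethylsilyloxymethyl)-10,10-dimethyl-3,7-dioxo-2-oxaspiro[5.5]undec-8-ene-4-carboxylate (both C8 epimers)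
Conditions: LiN(SiMe3)2 (2.2 equiv), THF, −78 °C; allyl chloroformate
Reagents that add atoms: allyl chloroformate (14), C=CCOC(Cl)=O
Why: Claisen-type C-acylation of the lactone lithium enolate; ring A has no enolisable hydrogen, so only C8 is deprotonated, and the second equivalent of base absorbs the more acidic product.

Step 9
Reactants: 15 allyl (6S,11R)-11-(tert-butyldimethylsilyloxymethyl)-10,10-dimethyl-3,7-dioxo-2-oxaspiro[5.5]undec-8-ene-4-carboxylate
Product: 17 allyl (6S,11R)-11-(tert-butyldimethylsilyloxymethyl)-10,10-dimethyl-3,7-dioxo-2-oxaspiro[5.5]undeca-4,8-diene-4-carboxylate, via C8 phenylselenide 16 (not isolated)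
Conditions: NaH, THF, 0 °C; PhSeCl; then 30% H2O2, CH2Cl2, 0 → 20 °C
Reagents that add atoms: none
Why: Selenation of the malonate-type anion and selenoxide syn-elimination can remove only a C9 hydrogen, giving the doubly activated C8=C9 dienophile.

Step 10
Reactants: 18 1,2-bis(trimethylsilyloxy)cyclobutene; 19 4-methoxybenzenethiol
Product: 21 2-(4-methoxyphenylthio)cyclobutanone, via 2-hydroxycyclobutanone 20 (not isolated)
Conditions: MeOH, 20 °C; evaporate; then 19, TsOH (cat.), PhH, 20 °C
Reagents that add atoms: 4-methoxybenzenethiol (19), COc1ccc(S)cc1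
Why: Methanolysis frees the α-ketol, which exchanges hydroxyl for arylthio under acid catalysis (known α-ketol to α-sulfenyl ketone condensation).

Step 11
Reactants: 21 2-(4-methoxyphenylthio)cyclobutanone
Product: 22 1-acetoxy-2-(4-methoxyphenylthio)cyclobut-1-ene
Conditions: Ac2O, Et3N, DMAP (cat.), CH2Cl2, 0 → 20 °C
Reagents that add atoms: acetic anhydride, CC(=O)OC(C)=O
Why: O-acetylation of the acidic α-sulfenyl ketone under acyl-transfer catalysis gives the enol acetate on the sulfur-bearing side.

Step 12
Reactants: 22 1-acetoxy-2-(4-methoxyphenylthio)cyclobut-1-ene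
Product: 23 2-acetoxy-3-(4-methoxyphenylthio)buta-1,3-diene
Conditions: flash vacuum pyrolysis, 350 °C, 0.1 Torr
Reagents that add atoms: none
Why: Thermal conrotatory 4π electrocyclic ring opening of the cyclobutene gives the 2,3-disubstituted diene.

Step 13
Reactants: 17 allyl (6S,11R)-11-(tert-butyldimethylsilyloxymethyl)-10,10-dimethyl-3,7-dioxo-2-oxaspiro[5.5]undeca-4,8-diene-4-carboxylate; 23 2-acetoxy-3-(4-methoxyphenylthio)buta-1,3-diene
Product: 24 Diels–Alder adduct: ring C cis-fused to the lactone; C8 allyl ester; C12=C13 with 13-acetoxy and 12-arylthio; H9 cis to the C8 ester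
Conditions: ZnCl2 (0.3 equiv), CH2Cl2, 0 → 20 °C
Reagents that add atoms: 2-acetoxy-3-(4-methoxyphenylthio)buta-1,3-diene (23), CC(=O)OC(=C)C(=C)Sc1ccc(OC)cc1
Why: Diels–Alder reaction of a chelated alkylidene-malonate-type dienophile: the arylthio group outweighs the acetoxy group, so its neighbouring terminus (C11) bonds to the electrophilic C9 and C14 to C8 (oxygen ends on C13); suprafacial addition makes ring C cis-fused, and the diene should approach the lactone face flanked by the flat C1 carbonyl, anti to C5 with its silyloxymethyl and gem-dimethyl neighbours, which sets C8 and C9.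

Step 14
Reactants: 24 Diels–Alder adduct
Product: 25 C13 ketone with 12-(4-methoxyphenylthio) group (both C12 epimers); C8 allyl ester
Conditions: K2CO3, MeOH, 0 °C
Reagents that add atoms: none
Why: Mild methanolysis (transesterification) should cleave the enol acetate far faster than the hindered allyl ester or the lactone and release the C13 ketone.

Step 15
Reactants: 25 C13 ketone with 12-(4-methoxyphenylthio) group
Product: 26 C13 ketone: cis-fused cyclohexanone lactone with C8 allyl ester
Conditions: SmI2 (2.2 equiv), THF–MeOH, −78 °C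
Reagents that add atoms: none
Why: SmI2 cleaves a C–S bond α to a ketone by two-electron reduction to the samarium enolate (reductive desulfenylation), and at −78 °C the conjugated ring A ketone should not react.

Step 16
Reactants: 26 C13 ketone; 27 ethynylmagnesium bromide
Product: 28 C13 ethynyl carbinol: ethynyl cis to the C8 allyl ester; hydroxyl cis to the lactone carbonyl C7
Conditions: CeCl3 (anhydrous), THF, −78 °C
Reagents that add atoms: ethynylmagnesium bromide (27), C#C[Mg]Br
Why: 1,2-Addition of the cerium acetylide: the saturated C13 ketone is far more reactive than the conjugated, α-quaternary C1 ketone, and in the ring C chair with C10 equatorial the lactone carbonyl C7 is axial on C8, so equatorial attack anti to it places the ethynyl group cis to the equatorial C15 ester.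

Step 17
Reactants: 28 C13 ethynyl carbinol
Product: 29 C13 triethylsilyl ether of 28
Conditions: TESOTf, 2,6-lutidine, CH2Cl2, −78 → 0 °C
Reagents that add atoms: triethylsilyl trifluoromethanesulfonate, CC[Si](CC)(CC)OS(=O)(=O)C(F)(F)F
Why: Silyl triflate silylation of a tertiary alcohol; the ether blocks acyl transfer from the lactone and, by seeking an equatorial site, favours the ring C chair in which C15 and the ethynyl group are both axial.

Step 18
Reactants: 29 C13 triethylsilyl ether
Product: 30 C8 carboxylic acid (C15 acid) of 29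
Conditions: Pd(PPh3)4 (5 mol %), morpholine, THF, 0 → 20 °C; cold aq. citric acid
Reagents that add atoms: none
Why: Tsuji–Trost deallylation with zerovalent palladium and an amine allyl acceptor is neutral and should leave the lactone, silyl ethers, enone and alkyne intact; the malonic-type acid is kept cold to avoid decarboxylation.

Step 19
Reactants: 30 C8 carboxylic acid
Product: 31 Se-phenyl selenoester: C8–C(=O)SePh; C13 ethynyl (cis to C15) with OTES; ring A enone; C6 OTBS
Conditions: (PhSe)2, Bu3P, CH2Cl2, 0 → 20 °C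
Reagents that add atoms: diphenyl diselenide, c1ccc(cc1)[Se][Se]c1ccccc1
Why: Phosphine/diselenide activation (acyloxyphosphonium, then attack of phenylselenolate) converts hindered acids into Se-phenyl selenoesters under neutral conditions.

Step 20
Reactants: 31 Se-phenyl selenoester
Product: 32 15-oxo-16-methylene bicyclo[3.2.1]octane lactone (13-OTES; 6-OTBS; ring A enone)
Conditions: Bu3SnH (1.3 equiv, syringe pump), 2,2'-azobis(4-methoxy-2,4-dimethylvaleronitrile), PhH (0.01 M), 30 °C, CO (20 atm)
Reagents that add atoms: none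
Why: Bu3Sn• abstracts the phenylseleno group of 31 to give the σ-acyl radical at C15, which adds to the internal alkyne carbon C16 and forms C15–C16; the vinyl radical at C17 then takes a hydrogen atom from Bu3SnH. The closest known reaction type is the tin-hydride-mediated cyclisation of acyl radicals from Se-phenyl selenoesters onto alkynes and alkenes. Ring D (C8–C15–C16–C13–C14) closes in the 5-exo-dig mode and completes the bicyclo[3.2.1]octane with the ketone at its final oxidation level. No stereocentre is created (C16 stays sp2); the ring can form only because C15 and the ethynyl group are cis-1,3 on ring C, and the equatorial-seeking OSiEt3 group favours the chair in which both are axial. Ring closure must outrun loss of CO (which would leave a C8 radical stabilised by the lactone carbonyl) and hydrogen transfer to the acyl radical; low-temperature initiation, CO pressure and slow hydride addition at high dilution serve this, and the β-hindered ring A enone is too remote and too slow an acceptor to compete.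

Step 21
Reactants: 32 15-oxo-16-methylene lactone
Product: 33 16-methyl ketone (13-OTES; 6-OTBS; H16 exo; C17 endo)
Conditions: H2 (1 atm), RhCl(PPh3)3 (10 mol %), PhH, 20 °C
Reagents that add atoms: none
Why: Homogeneous hydrogenation with RhCl(PPh3)3 should select the unhindered exocyclic 1,1-disubstituted alkene over the ring A enone with its neopentyl β-carbon, and hydrogen should add from the exo face of the two-carbon bridge (the side of C14), placing C17 endo as in the target.

Step 22
Reactants: 33 16-methyl ketone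
Product: 34 target CNP0533761.1
Conditions: HF·pyridine, THF–pyridine, 0 → 20 °C
Reagents that add atoms: none
Why: Fluoride cleavage of both silyl ethers under acidic, non-basic conditions avoids retro-aldol opening of the C13 hydroxy C15 ketone.

**Compound list**
1 | 4,4-dimethylcyclohex-2-en-1-one | CC1(C)CCC(=O)C=C1 | starting material
2 | 4,4-dimethylcyclohexa-2,5-dien-1-one | CC1(C)C=CC(=O)C=C1 | intermediate
3 | potassium vinyltrifluoroborate | C=C[B-](F)(F)F.[K+] | starting material
4 | (R)-5-ethenyl-4,4-dimethylcyclohex-2-en-1-one | O=C1C=CC(C)(C)[C@H](C1)C=C | intermediate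
5 | (S)-2,2-dimethyl-5-oxocyclohex-3-ene-1-carbaldehyde | O=C1C=CC(C)(C)[C@H](C1)C=O | intermediate
6 | (S)-5-(hydroxymethyl)-4,4-dimethylcyclohex-2-en-1-one | O=C1C=CC(C)(C)[C@H](C1)CO | intermediate
7 | (S)-5-(tert-butyldimethylsilyloxymethyl)-4,4-dimethylcyclohex-2-en-1-one | O=C1C=CC(C)(C)[C@H](C1)CO[Si](C)(C)C(C)(C)C | intermediate
8 | ethyl formate | CCOC=O | starting material
9 | (5R,6Z)-5-(tert-butyldimethylsilyloxymethyl)-6-(hydroxymethylidene)-4,4-dimethylcyclohex-2-en-1-one | O=C1C=CC(C)(C)[C@@H](CO[Si](C)(C)C(C)(C)C)/C1=C/O | intermediate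
10 | 2,2,2-trifluoroethyl acrylate | C=CC(=O)OCC(F)(F)F | starting material
11 | 2,2,2-trifluoroethyl 3-[(1S,6R)-6-(tert-butyldimethylsilyloxymethyl)-1-formyl-5,5-dimethyl-2-oxocyclohex-3-en-1-yl]propanoate | FC(F)(F)COC(=O)CC[C@]1(C=O)C(=O)C=CC(C)(C)[C@H]1CO[Si](C)(C)C(C)(C)C | intermediate
12 | hydroxy ester: 1-(hydroxymethyl) analogue of 11 | FC(F)(F)COC(=O)CC[C@]1(CO)C(=O)C=CC(C)(C)[C@H]1CO[Si](C)(C)C(C)(C)C | intermediate
13 | (6S,11R)-11-(tert-butyldimethylsilyloxymethyl)-10,10-dimethyl-2-oxaspiro[5.5]undec-8-ene-3,7-dione | O=C1CC[C@]2(CO1)C(=O)C=CC(C)(C)[C@H]2CO[Si](C)(C)C(C)(C)C | intermediate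
14 | allyl chloroformate | C=CCOC(Cl)=O | starting material
15 | allyl (6S,11R)-11-(tert-butyldimethylsilyloxymethyl)-10,10-dimethyl-3,7-dioxo-2-oxaspiro[5.5]undec-8-ene-4-carboxylate (C8 epimers) | C=CCOC(=O)C2C[C@]1(COC2=O)C(=O)C=CC(C)(C)[C@H]1CO[Si](C)(C)C(C)(C)C | intermediate
16 | C8 phenylselenide of 15 | C=CCOC(=O)C2([Se]c3ccccc3)C[C@]1(COC2=O)C(=O)C=CC(C)(C)[C@H]1CO[Si](C)(C)C(C)(C)C | intermediate
17 | allyl (6S,11R)-11-(tert-butyldimethylsilyloxymethyl)-10,10-dimethyl-3,7-dioxo-2-oxaspiro[5.5]undeca-4,8-diene-4-carboxylate | C=CCOC(=O)C2=C[C@]1(COC2=O)C(=O)C=CC(C)(C)[C@H]1CO[Si](C)(C)C(C)(C)C | intermediate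
18 | 1,2-bis(trimethylsilyloxy)cyclobutene | C[Si](C)(C)OC1=C(O[Si](C)(C)C)CC1 | starting material
19 | 4-methoxybenzenethiol | COc1ccc(S)cc1 | starting material
20 | 2-hydroxycyclobutanone | O=C1CCC1O | intermediate
21 | 2-(4-methoxyphenylthio)cyclobutanone | COc1ccc(SC2CCC2=O)cc1 | intermediate
22 | 1-acetoxy-2-(4-methoxyphenylthio)cyclobut-1-ene | CC(=O)OC1=C(Sc2ccc(OC)cc2)CC1 | intermediate
23 | 2-acetoxy-3-(4-methoxyphenylthio)buta-1,3-diene | CC(=O)OC(=C)C(=C)Sc1ccc(OC)cc1 | intermediate
24 | Diels–Alder adduct (C8 allyl ester; 13-acetoxy-12-arylthio C12=C13; cis-fused) | C=CCOC(=O)[C@]23CC(OC(C)=O)=C(Sc4ccc(OC)cc4)C[C@H]2[C@]1(COC3=O)C(=O)C=CC(C)(C)[C@H]1CO[Si](C)(C)C(C)(C)C | intermediate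
25 | 12-arylthio C13 ketone (C12 epimers) | C=CCOC(=O)[C@]23CC(=O)C(Sc4ccc(OC)cc4)C[C@H]2[C@]1(COC3=O)C(=O)C=CC(C)(C)[C@H]1CO[Si](C)(C)C(C)(C)C | intermediate
26 | C13 ketone with C8 allyl ester | C=CCOC(=O)[C@]23CC(=O)CC[C@H]2[C@]1(COC3=O)C(=O)C=CC(C)(C)[C@H]1CO[Si](C)(C)C(C)(C)C | intermediate
27 | ethynylmagnesium bromide | C#C[Mg]Br | starting material
28 | C13 ethynyl carbinol (ethynyl cis to C15) | C=CCOC(=O)[C@]23C[C@](O)(C#C)CC[C@H]2[C@]1(COC3=O)C(=O)C=CC(C)(C)[C@H]1CO[Si](C)(C)C(C)(C)C | intermediate
29 | C13 triethylsilyl ether of 28 | C=CCOC(=O)[C@]23C[C@](O[Si](CC)(CC)CC)(C#C)CC[C@H]2[C@]1(COC3=O)C(=O)C=CC(C)(C)[C@H]1CO[Si](C)(C)C(C)(C)C | intermediate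
30 | C8 carboxylic acid | OC(=O)[C@]23C[C@](O[Si](CC)(CC)CC)(C#C)CC[C@H]2[C@]1(COC3=O)C(=O)C=CC(C)(C)[C@H]1CO[Si](C)(C)C(C)(C)C | intermediate
31 | Se-phenyl selenoester (key-step precursor) | O=C([Se]c4ccccc4)[C@]23C[C@](O[Si](CC)(CC)CC)(C#C)CC[C@H]2[C@]1(COC3=O)C(=O)C=CC(C)(C)[C@H]1CO[Si](C)(C)C(C)(C)C | intermediate
32 | 15-oxo-16-methylene bicyclo[3.2.1]octane lactone (key-step product) | C=C1C(=O)[C@]23C[C@@]1(O[Si](CC)(CC)CC)CC[C@H]2[C@]1(COC3=O)C(=O)C=CC(C)(C)[C@H]1CO[Si](C)(C)C(C)(C)C | intermediate
33 | 16-methyl ketone, bis-silyl ether | C[C@H]1C(=O)[C@]23C[C@@]1(O[Si](CC)(CC)CC)CC[C@H]2[C@]1(COC3=O)C(=O)C=CC(C)(C)[C@H]1CO[Si](C)(C)C(C)(C)C | intermediate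
34 | CNP0533761.1 | C[C@H]1C(=O)[C@]23C[C@@]1(O)CC[C@H]2[C@]1(COC3=O)C(=O)C=CC(C)(C)[C@H]1CO | target

**Count and risks**
Total: 22 steps. Longest linear sequence: 19 steps (steps 1–9 and 13–22); the diene 23 takes 3 steps.

The step most likely to fail is step 20. The acyl radical may lose CO faster than it cyclises, because decarbonylation gives a tertiary C8 radical stabilised by the lactone carbonyl, and closure needs ring C to reach the chair with C10 axial; hydrogen transfer to the acyl radical is a second drain. The fallback sets out from 31. Reduction of the selenoester with Bu3SnH under Pd(PPh3)4 catalysis, which passes through no free acyl radical, would give the C15 aldehyde F1. SmI2 with t-BuOH in THF at −78 °C would then form the ketyl, which cannot lose CO, and close ring D by 5-exo-dig addition to the alkyne to give the C15 allylic alcohol F2. Dess–Martin oxidation of F2 comes back to the route at 32.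

Second is step 13. The 2,3-disubstituted diene may fail to engage C9, which is neopentyl next to the spiro centre, or the acetoxy group may compete with sulfur in steering the orientation. The fallback sets out from 17. Cycloaddition with buta-1,3-diene (ZnCl2, CH2Cl2, or 110 °C in a sealed tube), which is unhindered and raises no orientation question, would give the cyclohexene allyl ester F3. Pd(PPh3)4 and morpholine would free the C15 acid F4, and iodolactonisation (I2, NaHCO3, MeCN–H2O) would place oxygen on C13 through five-membered lactone closure, giving the iodo lactone F5. Bu3SnH/AIBN would remove iodine to give the bridged lactone F6, and allyl alcohol with K2CO3 at 0 °C would open this strained lactone to the C13 hydroxy allyl ester F7. Dess–Martin oxidation of F7 comes back to the route at 26.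

Third is step 16. The slim acetylide may attack C13 axially and end up trans to C15, or the new alkoxide may take over the lactone acyl group. The fallback sets out from 26. Addition of 2-lithio-1,3-dithiane (from 1,3-dithiane and BuLi, THF, −78 °C), a bulky formyl anion equivalent that attacks cyclohexanones equatorially, would give the dithianyl carbinol F8. TESOTf and 2,6-lutidine would give the silyl ether F9, and MeI with CaCO3 in aqueous MeCN would unmask the α-silyloxy aldehyde F10. Ohira–Bestmann homologation (dimethyl (1-diazo-2-oxopropyl)phosphonate, K2CO3, MeOH, 0 °C) would turn the formyl group into the ethynyl group and come back to the route at 29.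

**Further compounds**
F1 | step 20 | C15 aldehyde (C8 formyl; C13 ethynyl OTES) | O=C[C@]23C[C@](O[Si](CC)(CC)CC)(C#C)CC[C@H]2[C@]1(COC3=O)C(=O)C=CC(C)(C)[C@H]1CO[Si](C)(C)C(C)(C)C
F2 | step 20 | C15 allylic alcohol (16-methylene; C15 epimers) | C=C1C(O)[C@]23C[C@@]1(O[Si](CC)(CC)CC)CC[C@H]2[C@]1(COC3=O)C(=O)C=CC(C)(C)[C@H]1CO[Si](C)(C)C(C)(C)C
F3 | step 13 | butadiene adduct: C12=C13 cyclohexene with C8 allyl ester | C=CCOC(=O)[C@]23CC=CC[C@H]2[C@]1(COC3=O)C(=O)C=CC(C)(C)[C@H]1CO[Si](C)(C)C(C)(C)C
F4 | step 13 | C15 acid of F3 | OC(=O)[C@]23CC=CC[C@H]2[C@]1(COC3=O)C(=O)C=CC(C)(C)[C@H]1CO[Si](C)(C)C(C)(C)C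
F5 | step 13 | iodo lactone (C15–O–C13 bridge; 12-iodo trans to oxygen) | O=C4[C@]23C[C@H](O4)[C@@H](I)C[C@H]2[C@]1(COC3=O)C(=O)C=CC(C)(C)[C@H]1CO[Si](C)(C)C(C)(C)C
F6 | step 13 | bridged lactone (C15–O–C13) | O=C4[C@]23C[C@H](O4)CC[C@H]2[C@]1(COC3=O)C(=O)C=CC(C)(C)[C@H]1CO[Si](C)(C)C(C)(C)C
F7 | step 13 | C13 hydroxy allyl ester (hydroxyl cis to C15) | C=CCOC(=O)[C@]23C[C@H](O)CC[C@H]2[C@]1(COC3=O)C(=O)C=CC(C)(C)[C@H]1CO[Si](C)(C)C(C)(C)C
F8 | step 16 | C13 (1,3-dithian-2-yl) carbinol | C=CCOC(=O)[C@]23C[C@](O)(C4SCCCS4)CC[C@H]2[C@]1(COC3=O)C(=O)C=CC(C)(C)[C@H]1CO[Si](C)(C)C(C)(C)C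
F9 | step 16 | triethylsilyl ether of F8 | C=CCOC(=O)[C@]23C[C@](O[Si](CC)(CC)CC)(C4SCCCS4)CC[C@H]2[C@]1(COC3=O)C(=O)C=CC(C)(C)[C@H]1CO[Si](C)(C)C(C)(C)C
F10 | step 16 | C13 formyl triethylsilyl ether | C=CCOC(=O)[C@]23C[C@](O[Si](CC)(CC)CC)(C=O)CC[C@H]2[C@]1(COC3=O)C(=O)C=CC(C)(C)[C@H]1CO[Si](C)(C)C(C)(C)C
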